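**Plan**
- Retrosynthesis: the three O-benzyl groups come off last; the pyranone of the protected flavone is then cut at O1–C8a, C4–C4a and O1–C2, giving a ring A aryne and a ring B arylpropiolic acid.
- Enabling feature: C4a and C8a are neighbouring ring A carbons that carry the acyl carbon and the ring oxygen, and the C5 oxygen next to C4a polarises an aryne drawn across C4a–C8a.
- Forward, ring A: methyl 4-O-methylgallate is benzylated, taken to the aldehyde, converted to the phenol by Baeyer–Villiger oxidation, brominated and turned into the ortho-silyl aryl triflate.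
- Forward, ring B: 2,5-dimethoxybenzaldehyde is converted to the phenol, benzylated, iodinated and coupled with propiolic acid.
- The two fragments are joined and the pyranone ring is closed in one operation, then hydrogenolysis gives the target; the target has no stereocenter, so only regiochemistry has to be controlled.

Key step: step 11

Remark: flavone numbering (O1, C2–C4, C4a, C5–C8, C8a) is used for the ring A carbons of the fragments as well, and the 3-benzyloxyaryne is assumed to follow the usual 3-alkoxyaryne preference for attack at the carbon remote from the alkoxy group.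

**Route**

Step 1
Reactants: 1 methyl 3,5-dihydroxy-4-methoxybenzoate
Product: 2 methyl 3,5-bis(benzyloxy)-4-methoxybenzoate
Conditions: BnBr (2.4 equiv), K2CO3, DMF, 60 °C
Reagents that add atoms: benzyl bromide, BrCc1ccccc1
Why: Williamson etherification of both phenols with K2CO3 in DMF is routine, and the methyl ester is inert to carbonate.

Step 2
Reactants: 2 methyl 3,5-bis(benzyloxy)-4-methoxybenzoate
Product: 3 [3,5-bis(benzyloxy)-4-methoxyphenyl]methanol
Conditions: LiAlH4, THF, 0 °C to rt; aqueous work-up
Reagents that add atoms: none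
Why: Hydride reduction of the benzoate ester with LiAlH4 should stop at the benzylic alcohol and leave the aryl benzyl and methyl ethers untouched.

Step 3
Reactants: 3 [3,5-bis(benzyloxy)-4-methoxyphenyl]methanol
Product: 4 3,5-bis(benzyloxy)-4-methoxybenzaldehyde
Conditions: activated MnO2 (excess), CH2Cl2, rt
Reagents that add atoms: none
Why: Heterogeneous MnO2 oxidation is selective for benzylic alcohols and should stop cleanly at the aldehyde.

Step 4
Reactants: 4 3,5-bis(benzyloxy)-4-methoxybenzaldehyde
Product: 6 3,5-bis(benzyloxy)-4-methoxyphenol, via 3,5-bis(benzyloxy)-4-methoxyphenyl formate 5 (not isolated)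
Conditions: mCPBA, CH2Cl2, 0 °C to rt; aq. Na2S2O3 quench; then K2CO3 (cat.), MeOH, rt
Reagents that add atoms: meta-chloroperoxybenzoic acid, OOC(=O)c1cccc(Cl)c1
Why: In this Baeyer–Villiger (Dakin-type) oxidation the electron-rich trialkoxyaryl group migrates to oxygen to give the aryl formate, which mild methanolysis should cleave to the phenol.

Step 5
Reactants: 6 3,5-bis(benzyloxy)-4-methoxyphenol
Product: 7 3,5-bis(benzyloxy)-2-bromo-4-methoxyphenol
Conditions: NBS (1.0 equiv), CH2Cl2, −78 to 0 °C, dark
Reagents that add atoms: N-bromosuccinimide, O=C1CCC(=O)N1Br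
Why: Electrophilic aromatic bromination can only go ortho to the free hydroxyl (two equivalent sites, para position blocked), and one equivalent of NBS at low temperature should hold it at the monobromide.

Step 6
Reactants: 7 3,5-bis(benzyloxy)-2-bromo-4-methoxyphenol
Product: 11 3,5-bis(benzyloxy)-4-methoxy-2-(trimethylsilyl)phenyl trifluoromethanesulfonate, via bromoaryl trimethylsilyl ether 8 (not isolated), via 2-lithioaryl trimethylsilyl ether 9 (not isolated), via lithium 2-(trimethylsilyl)phenolate 10 (not isolated)
Conditions: HMDS, THF, 70 °C, then volatiles removed; n-BuLi, THF, −100 to −80 °C; Tf2O, −100 °C to rt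
Reagents that add atoms: hexamethyldisilazane, C[Si](C)(C)N[Si](C)(C)C; trifluoromethanesulfonic anhydride, O=S(=O)(OS(=O)(=O)C(F)(F)F)C(F)(F)F
Why: O-silylation, bromine–lithium exchange and a 1,3 oxygen-to-carbon silyl shift (retro-Brook rearrangement) should give the ortho-silyl phenoxide that Tf2O traps, which is the standard entry to Kobayashi-type aryne precursors.

Step 7
Reactants: 12 2,5-dimethoxybenzaldehyde
Product: 14 2,5-dimethoxyphenol, via 2,5-dimethoxyphenyl formate 13 (not isolated)
Conditions: mCPBA, CH2Cl2, rt; aq. Na2S2O3 quench; then K2CO3 (cat.), MeOH, rt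
Reagents that add atoms: meta-chloroperoxybenzoic acid, OOC(=O)c1cccc(Cl)c1
Why: Baeyer–Villiger oxidation of this ortho-methoxybenzaldehyde proceeds by aryl migration, and methanolysis of the formate should release the phenol.

Step 8
Reactants: 14 2,5-dimethoxyphenol
Product: 15 2-(benzyloxy)-1,4-dimethoxybenzene
Conditions: BnBr, K2CO3, DMF, 60 °C
Reagents that add atoms: benzyl bromide, BrCc1ccccc1
Why: Williamson etherification of a simple phenol.

Step 9
Reactants: 15 2-(benzyloxy)-1,4-dimethoxybenzene
Product: 16 1-(benzyloxy)-4-iodo-2,5-dimethoxybenzene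
Conditions: NIS (1.05 equiv), TFA (cat.), MeCN, rt, dark
Reagents that add atoms: N-iodosuccinimide, O=C1CCC(=O)N1I
Why: Electrophilic aromatic iodination of a 1,2,4-trialkoxybenzene should go to the one position that is para to one alkoxy group (here benzyloxy) and ortho to another, the other free sites being less activated or flanked.

Step 10
Reactants: 16 1-(benzyloxy)-4-iodo-2,5-dimethoxybenzene; 17 propiolic acid
Product: 18 3-[4-(benzyloxy)-2,5-dimethoxyphenyl]prop-2-ynoic acid
Conditions: Pd(PPh3)4 (5 mol %), DBU (2.4 equiv), DMSO, 25–35 °C; then cold dilute HCl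
Reagents that add atoms: none
Why: Copper-free Sonogashira-type coupling of aryl iodides with propiolic acid under zerovalent palladium and DBU gives arylpropiolic acids near ambient temperature, where decarboxylation of the product is slow.

Step 11
Reactants: 11 3,5-bis(benzyloxy)-4-methoxy-2-(trimethylsilyl)phenyl trifluoromethanesulfonate; 18 3-[4-(benzyloxy)-2,5-dimethoxyphenyl]prop-2-ynoic acid
Product: 22 5,7-bis(benzyloxy)-2-[4-(benzyloxy)-2,5-dimethoxyphenyl]-6-methoxy-4H-chromen-4-one, via 3,5-bis(benzyloxy)-4-methoxybenzyne 19 (not isolated), via ortho-cesio aryl propiolate 20 (not isolated), via cesium 2-(arylpropioloyl)phenolate 21 (not isolated)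
Conditions: CsF (4 equiv), THF, 125 °C, sealed tube; 11 in 1.5-fold excess
Reagents that add atoms: none
Why: Fluoride attacks silicon of 11 and triflate leaves to give aryne 19, the carboxylate of 18 adds through oxygen at C8a, and the C4a aryl anion 20 attacks its own ester carbonyl through a four-membered transition state with cleavage of the acyl C–O bond, which amounts to insertion of the aryne into the acid C–O bond and gives ketone phenoxide 21. Phenoxide 21 then adds to the β-carbon of the ynone and protonation completes the pyranone, so that C8a–O1, C4a–C4 and O1–C2 all form in one flask. The closest known reaction type is the fluoride-mediated insertion of arynes into the C–O bond of carboxylic acids to give ortho-hydroxyaryl ketones, which with arylpropiolic acids is known to continue to flavones. The single ring closed is the pyranone, by 6-endo-dig oxa-Michael addition, and no stereocenter is formed. The step needs regioselective addition to the unsymmetrical aryne, and the inductively withdrawing benzyloxy group at C5 should make C8a the more linear, more electrophilic terminus and place the developing negative charge at C4a beside that oxygen, so that the carbonyl ends up peri to the C5 oxygen as the target requires. It also needs 6-endo rather than 5-exo closure, which the aprotic medium and the β-electrophilic ynone should secure, and because both partners carry only ether groups no other nucleophile competes for the aryne.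

Step 12
Reactants: 22 5,7-bis(benzyloxy)-2-[4-(benzyloxy)-2,5-dimethoxyphenyl]-6-methoxy-4H-chromen-4-one
Product: 23 5,7-dihydroxy-2-(4-hydroxy-2,5-dimethoxyphenyl)-6-methoxy-4H-chromen-4-one
Conditions: H2 (1 atm), 10% Pd/C, EtOAc/MeOH, rt
Reagents that add atoms: none
Why: Hydrogenolysis of aryl benzyl ethers over Pd/C is fast at ambient pressure, whereas the cross-conjugated C2–C3 bond of a flavone is reduced far more slowly, so stopping after three equivalents of hydrogen should give the triol.

**Compound list**
1 | methyl 3,5-dihydroxy-4-methoxybenzoate | COC(=O)c1cc(O)c(OC)c(O)c1 | starting material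
2 | methyl 3,5-bis(benzyloxy)-4-methoxybenzoate | COC(=O)c1cc(OCc2ccccc2)c(OC)c(OCc2ccccc2)c1 | intermediate
3 | [3,5-bis(benzyloxy)-4-methoxyphenyl]methanol | OCc1cc(OCc2ccccc2)c(OC)c(OCc2ccccc2)c1 | intermediate
4 | 3,5-bis(benzyloxy)-4-methoxybenzaldehyde | O=Cc1cc(OCc2ccccc2)c(OC)c(OCc2ccccc2)c1 | intermediate
5 | 3,5-bis(benzyloxy)-4-methoxyphenyl formate | O=COc1cc(OCc2ccccc2)c(OC)c(OCc2ccccc2)c1 | intermediate
6 | 3,5-bis(benzyloxy)-4-methoxyphenol | Oc1cc(OCc2ccccc2)c(OC)c(OCc2ccccc2)c1 | intermediate
7 | 3,5-bis(benzyloxy)-2-bromo-4-methoxyphenol | Oc1cc(OCc2ccccc2)c(OC)c(OCc2ccccc2)c1Br | intermediate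
8 | [3,5-bis(benzyloxy)-2-bromo-4-methoxyphenoxy]trimethylsilane | C[Si](C)(C)Oc1cc(OCc2ccccc2)c(OC)c(OCc2ccccc2)c1Br | intermediate
9 | [3,5-bis(benzyloxy)-2-lithio-4-methoxyphenoxy]trimethylsilane | C[Si](C)(C)Oc1cc(OCc2ccccc2)c(OC)c(OCc2ccccc2)c1[Li] | intermediate
10 | lithium 3,5-bis(benzyloxy)-4-methoxy-2-(trimethylsilyl)phenolate | [Li+].[O-]c1cc(OCc2ccccc2)c(OC)c(OCc2ccccc2)c1[Si](C)(C)C | intermediate
11 | 3,5-bis(benzyloxy)-4-methoxy-2-(trimethylsilyl)phenyl trifluoromethanesulfonate | COc1c(OCc2ccccc2)cc(OS(=O)(=O)C(F)(F)F)c([Si](C)(C)C)c1OCc1ccccc1 | intermediate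
12 | 2,5-dimethoxybenzaldehyde | COc1ccc(OC)c(C=O)c1 | starting material
13 | 2,5-dimethoxyphenyl formate | COc1ccc(OC)c(OC=O)c1 | intermediate
14 | 2,5-dimethoxyphenol | COc1ccc(OC)c(O)c1 | intermediate
15 | 2-(benzyloxy)-1,4-dimethoxybenzene | COc1ccc(OC)c(OCc2ccccc2)c1 | intermediate
16 | 1-(benzyloxy)-4-iodo-2,5-dimethoxybenzene | COc1cc(OCc2ccccc2)c(OC)cc1I | intermediate
17 | propiolic acid (prop-2-ynoic acid) | OC(=O)C#C | starting material
18 | 3-[4-(benzyloxy)-2,5-dimethoxyphenyl]prop-2-ynoic acid | OC(=O)C#Cc1cc(OC)c(OCc2ccccc2)cc1OC | intermediate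
19 | 3,5-bis(benzyloxy)-4-methoxybenzyne (1,2-didehydro arene) | COC1=C(OCc2ccccc2)C#CC=C1OCc1ccccc1 | intermediate
20 | cesium 2,4-bis(benzyloxy)-6-({3-[4-(benzyloxy)-2,5-dimethoxyphenyl]prop-2-ynoyl}oxy)-3-methoxybenzen-1-ide | [Cs+].COc1cc(C#CC(=O)Oc2cc(OCc3ccccc3)c(OC)c(OCc3ccccc3)[c-]2)c(OC)cc1OCc1ccccc1 | intermediate
21 | cesium 3,5-bis(benzyloxy)-2-{3-[4-(benzyloxy)-2,5-dimethoxyphenyl]prop-2-ynoyl}-4-methoxyphenolate | [Cs+].COc1cc(C#CC(=O)c2c([O-])cc(OCc3ccccc3)c(OC)c2OCc2ccccc2)c(OC)cc1OCc1ccccc1 | intermediate
22 | 5,7-bis(benzyloxy)-2-[4-(benzyloxy)-2,5-dimethoxyphenyl]-6-methoxy-4H-chromen-4-one | COc1cc(OCc2ccccc2)c(OC)cc1-c1cc(=O)c2c(OCc3ccccc3)c(OC)c(OCc3ccccc3)cc2o1 | intermediate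
23 | 5,7-dihydroxy-2-(4-hydroxy-2,5-dimethoxyphenyl)-6-methoxy-4H-chromen-4-one | COc1cc(-c2cc(=O)c3c(O)c(OC)c(O)cc3o2)c(OC)cc1O | target

**Step count**
Total: 12 steps. Longest linear sequence: 8 steps (steps 1–6, 11 and 12); the ring B branch (steps 7–10) joins at step 11.

**Steps most likely to fail**

Step 11. The aryl anion may be protonated before the acyl shift, which would stall the sequence at the aryl ester. The propiolate may also lose CO2 at 125 °C, or the carboxylate may add in part at the wrong aryne carbon. The fallback builds the pyranone by palladium-catalysed carbonylative annulation; it sets out from 6 and 18 and comes back at 22. Phenol 6 would be iodinated (NIS, CH2Cl2, 0 °C) to 3,5-bis(benzyloxy)-2-iodo-4-methoxyphenol F1. Acid 18 would be protodecarboxylated (CuCl cat., Et3N, MeCN, 60 °C) to 1-(benzyloxy)-4-ethynyl-2,5-dimethoxybenzene F2. F1, F2 and carbon monoxide would then be combined (PdCl2(dppf), Et2NH, 120 °C) in a carbonylative Sonogashira coupling whose ynone cyclises in the amine medium to 22. The position of the iodine fixes the regiochemistry without an aryne.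

Step 6. The oxygen-to-carbon silyl shift may be incomplete, the aryllithium may be quenched before it migrates, or the crowded lithium phenoxide may be triflated only sluggishly at low temperature. The fallback separates C–Si bond formation from triflation by carbamate-directed ortho-metalation; it sets out from 6 (so step 5 is bypassed as well) and comes back at 11. Phenol 6 would be treated with isopropyl isocyanate (Et3N cat., CH2Cl2) to give 3,5-bis(benzyloxy)-4-methoxyphenyl N-(propan-2-yl)carbamate F3. Transient N-silylation (TBSOTf, TMEDA, Et2O) would give 3,5-bis(benzyloxy)-4-methoxyphenyl N-[tert-butyl(dimethyl)silyl]-N-(propan-2-yl)carbamate F4. Lithiation between the carbamate and the benzyloxy group (n-BuLi, TMEDA, −78 °C) and quenching with TMSCl would give 3,5-bis(benzyloxy)-4-methoxy-2-(trimethylsilyl)phenyl N-[tert-butyl(dimethyl)silyl]-N-(propan-2-yl)carbamate F5. Aqueous NaHSO4 work-up would convert it into 3,5-bis(benzyloxy)-4-methoxy-2-(trimethylsilyl)phenyl N-(propan-2-yl)carbamate F6. Carbamate cleavage (DBU, Et2NH, MeCN, 40 °C) would release 3,5-bis(benzyloxy)-4-methoxy-2-(trimethylsilyl)phenol F7, and N-phenyl-bis(trifluoromethanesulfonimide) added to the same flask would give 11.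

Step 10. The coupled propiolate may decarboxylate under the basic palladium conditions and be arylated a second time to a diarylalkyne, or oxidative addition to the electron-rich iodide may be slow. The fallback introduces the alkyne and the carboxyl group separately; it sets out from 16 and comes back at 18. Iodide 16 would be coupled with ethynyltrimethylsilane (PdCl2(PPh3)2, CuI, Et3N, rt) to {[4-(benzyloxy)-2,5-dimethoxyphenyl]ethynyl}trimethylsilane F8. Fluoride-triggered carboxylation of the alkynylsilane (CsF, CO2 1 atm, DMSO, rt; then dilute HCl) would then give 18.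

**Further compounds**
F1 | step 11 | 3,5-bis(benzyloxy)-2-iodo-4-methoxyphenol | Oc1cc(OCc2ccccc2)c(OC)c(OCc2ccccc2)c1I
F2 | step 11 | 1-(benzyloxy)-4-ethynyl-2,5-dimethoxybenzene | C#Cc1cc(OC)c(OCc2ccccc2)cc1OC
F3 | step 6 | 3,5-bis(benzyloxy)-4-methoxyphenyl N-(propan-2-yl)carbamate | CC(C)NC(=O)Oc1cc(OCc2ccccc2)c(OC)c(OCc2ccccc2)c1
F4 | step 6 | 3,5-bis(benzyloxy)-4-methoxyphenyl N-[tert-butyl(dimethyl)silyl]-N-(propan-2-yl)carbamate | CC(C)N(C(=O)Oc1cc(OCc2ccccc2)c(OC)c(OCc2ccccc2)c1)[Si](C)(C)C(C)(C)C
F5 | step 6 | 3,5-bis(benzyloxy)-4-methoxy-2-(trimethylsilyl)phenyl N-[tert-butyl(dimethyl)silyl]-N-(propan-2-yl)carbamate | CC(C)N(C(=O)Oc1cc(OCc2ccccc2)c(OC)c(OCc2ccccc2)c1[Si](C)(C)C)[Si](C)(C)C(C)(C)C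
F6 | step 6 | 3,5-bis(benzyloxy)-4-methoxy-2-(trimethylsilyl)phenyl N-(propan-2-yl)carbamate | CC(C)NC(=O)Oc1cc(OCc2ccccc2)c(OC)c(OCc2ccccc2)c1[Si](C)(C)C
F7 | step 6 | 3,5-bis(benzyloxy)-4-methoxy-2-(trimethylsilyl)phenol | Oc1cc(OCc2ccccc2)c(OC)c(OCc2ccccc2)c1[Si](C)(C)C
F8 | step 10 | {[4-(benzyloxy)-2,5-dimethoxyphenyl]ethynyl}trimethylsilane | C[Si](C)(C)C#Cc1cc(OC)c(OCc2ccccc2)cc1OC
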